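The earlier runs and the new flask stem from a simulated flask with constants of no real substance.

The ash run, charged with 30 mM of starting material, reads 43 % of target at 2.50 h, and the larch flask, charged with 20 mM, reads 44 % at that time. In percent the two runs follow one curve, as for a pseudo-first-order loss of starting material under held gas.

| flask | starting material | gas phase | remark | time |
|---|---|---|---|---|
| larch | 20 mM | 4.3 mM (held) | the very flask that is asked about, followed so far |  |
| ash | 30 mM | 4.3 mM (held) | run made earlier |  |
| flask | 20 mM | 4.3 mM (held) |  | 10 h |

- larch (time / h: target / %): 0.667: 22; 1.33: 38; 2.00: 40; 2.50: 44; 3.00: 51
- ash (time / h: target / %): 0.833: 27; 2.50: 43; 5.00: 54; 8.00: 58; 10.0: 64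

(each reading ± 2 percentage points)

* target at 10 h, in percent of the starting material charged
* concentration of dissolved gas in solution at 10 h, in percent of saturation

- the numbers in the tables scatter by 2 percentage points (one standard deviation)
- at the start none of the gas phase is in solution

Both ends of that curve can be read. The first readings give an initial climb s = 0.327 /h as a fraction of the charge, and the last ash readings, taken as a plateau, average Y = 58.7 %. Joining them as y = Y(1 − exp(−N)) gives, for the larch flask at 10 h, N = s·t/Y = 5.57, the count of lifetimes of starting material passed. So the reckoning leaves exp(−N) = 0.380 % of starting material in the larch flask and puts target at 58.4 %.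

As a test, at 2.50 h the reckoning gives 1.39 lifetimes and 44.1 %, beside the two readings above, which went into neither s nor Y. But the ash readings climb from 54 % to 64 %, further than the scatter, so Y is the weaker end.

The forecast gives 63 % of target and 96 % of saturation, reasoning that “the ash curve should transfer directly to the larch flask”; its target stands above this reckoning.

The larch flask gives 54.9 % of target at 10 h, dissolved gas at 99.3 % of saturation, and 0.40 % of starting material, beside exp(−N) = 0.380 %.

    gas phase ⇌ dissolved gas, rate k1*(csat - [dissolved gas]) (kL = 140 /h)
    dissolved gas ⇌ dormant form (K = 140, k = 0.220 /h)
    dissolved gas → decomposed reagent (k = 0.700 /h)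
    target ⇌ isomer of the product (K = 0.550, k = 4.80 /h)
    dissolved gas + target → over-reacted product (k = 6.90 /M/h)
    starting material + dissolved gas → target (k = 130 /M/h)

At 3.07 h in the larch flask the forward step from target to isomer of the product, a step that also runs back, goes 160 times as fast as the step to over-reacted product. At 10 h the larch flask holds 30.3 % as isomer and 14.4 % as over-reacted product, and target lies 3.5 percentage points below the reckoned value. For a neighbour flask with the same charge, read at 15 h, N = 8.36 gives exp(−N) = 0.0234 % and target at 58.7 %; that flask holds 0.025 % of starting material, with target at 50.2 %.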